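Ring A carries methyl groups on both carbons that flank the spiro atom C6 (C1 and C5), so it maps onto 3,5-dimethylphenol with C3 as the phenol carbon and C6 para to it. The route rests on the C6–C11 disconnection: zerovalent palladium ionizes a Z-allylic carbonate tethered to C6 through C7–C8, and the phenolate para carbon attacks the allyl terminus C11. One operation dearomatizes ring A, creates the quaternary spiro carbon and closes ring B with the C9=C10 alkene that later carries the bromochloride. The precursor is (Z)-5-(4-hydroxy-2,6-dimethylphenyl)-3-methylpent-2-en-1-yl methyl carbonate.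

Key step: step 7

Remarks on the chemistry (one line each):
- Numbering: ring A is C1–C6 (C1 CHMe, C4 CHBr, C5 CMe2, C6 spiro) and ring B is C6–C11 (C9 CMeCl, C10 CHBr); names of all spiro compounds use these locants.
- The cyclization substrate must be a 5-aryl-3-methylpent-2-enyl carbonate: two CH2 groups (C7, C8) between arene and C9 give a six-membered ring B, whereas a hexenyl chain would give a seven-membered ring.
- Its alkene is built Z because C8 and C11 must be cis on C9=C10 inside ring B; an E substrate could close only after syn–anti isomerization through a tertiary σ-allyl palladium species.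
- In the achiral trienone 12 the two enones are enantiotopic, and a reagent adding to ring A meets the two ring B arms only as two CH2 groups, so such an addition cannot be relied on to fix C6; C6 is instead fixed by a catalyst that reads the two faces of C9=C10 (step 9).
- Assumption: the D-fructose-derived Shi ketone gives the (9S,10R)-oxirane, the sense it shows with 1-substituted cyclohexenes; if the sense were opposite, the enantiomeric ketone would be used.
- The CIP label at C6 changes along the route with substituent priorities (15 is 6R, the target is 6S); the geometry at C6 is the same from 15 onward.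

Step 1
Reactants: 1 4-bromo-3,5-dimethylphenol
Product: 2 (4-bromo-3,5-dimethylphenoxy)triisopropylsilane
Conditions: TIPSCl, imidazole, DMF, rt
Reagents that add atoms: chlorotriisopropylsilane, CC(C)[Si](Cl)(C(C)C)C(C)C
Why: Imidazole-promoted O-silylation of the phenol gives a triisopropylsilyl ether that tolerates the two Suzuki couplings and is later removed by fluoride without harm to an allylic carbonate.

Step 2
Reactants: 2 (4-bromo-3,5-dimethylphenoxy)triisopropylsilane; 3 4,4,5,5-tetramethyl-2-vinyl-1,3,2-dioxaborolane
Product: 4 (4-ethenyl-3,5-dimethylphenoxy)triisopropylsilane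
Conditions: Pd(OAc)2 (2 mol%), SPhos (2-dicyclohexylphosphino-2′,6′-dimethoxybiphenyl, 4 mol%), K3PO4, toluene/H2O, 80 °C
Reagents that add atoms: none
Why: Suzuki–Miyaura coupling of the di-ortho-substituted aryl bromide with the vinylboronate is well served by the bulky biarylphosphine, and the mild phosphate base leaves the aryl silyl ether intact.

Step 3
Reactants: 5 but-2-yn-1-ol
Product: 7 (Z)-3-iodobut-2-en-1-ol, via cyclic vinylalanate 6 (not isolated)
Conditions: NaAlH2(OCH2CH2OMe)2, THF, 0 °C to rt; then I2, THF, −78 °C to 0 °C
Reagents that add atoms: iodine, II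
Why: Hydroxyl-directed trans-hydroalumination of the propargylic alcohol places aluminium on C3 inside a five-membered alkoxyalanate, and iodinolysis with retention fixes the Z geometry (iodine cis to CH2OH).

Step 4
Reactants: 4 (4-ethenyl-3,5-dimethylphenoxy)triisopropylsilane; 7 (Z)-3-iodobut-2-en-1-ol
Product: 9 (Z)-5-[2,6-dimethyl-4-(triisopropylsilyloxy)phenyl]-3-methylpent-2-en-1-ol, via B-alkyl-9-BBN borane 8 (not isolated)
Conditions: 9-BBN, THF, rt; then 7, PdCl2(dppf) (5 mol%), 3 M aq. K3PO4, THF, rt
Reagents that add atoms: none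
Why: Anti-Markovnikov hydroboration of the styrene followed by B-alkyl Suzuki–Miyaura coupling, which proceeds with retention at the vinyl iodide, should give the trisubstituted alkene with the arylethyl chain cis to CH2OH (Z), the geometry the ring closure needs.

Step 5
Reactants: 9 (Z)-5-[2,6-dimethyl-4-(triisopropylsilyloxy)phenyl]-3-methylpent-2-en-1-ol
Product: 10 (Z)-5-[2,6-dimethyl-4-(triisopropylsilyloxy)phenyl]-3-methylpent-2-en-1-yl methyl carbonate
Conditions: ClCO2Me, pyridine, CH2Cl2, 0 °C
Reagents that add atoms: methyl chloroformate, COC(=O)Cl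
Why: Acylation of the primary allylic alcohol installs the leaving group that also supplies the methoxide base in the key step.

Step 6
Reactants: 10 (Z)-5-[2,6-dimethyl-4-(triisopropylsilyloxy)phenyl]-3-methylpent-2-en-1-yl methyl carbonate
Product: 11 (Z)-5-(4-hydroxy-2,6-dimethylphenyl)-3-methylpent-2-en-1-yl methyl carbonate
Conditions: Bu4NF, AcOH (1:1), THF, 0 °C
Reagents that add atoms: none
Why: Acetic acid-buffered fluoride cleaves the aryl silyl ether quickly (desilylation), and the buffer keeps the phenoxide from attacking the methyl carbonate.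

Step 7
Reactants: 11 (Z)-5-(4-hydroxy-2,6-dimethylphenyl)-3-methylpent-2-en-1-yl methyl carbonate
Product: 12 1,5,9-trimethylspiro[5.5]undeca-1,4,9-trien-3-one (achiral)
Conditions: Pd(PPh3)4 (5 mol%), CH2Cl2 (0.01 M), rt
Reagents that add atoms: none
Why: Zerovalent palladium ionizes the allylic carbonate with loss of CO2 to a cationic π-allyl complex spanning C9–C11, and the methoxide set free deprotonates the phenol. The Z geometry of 11 puts the tether carbon C8 in the anti position at C9, so the phenolate para carbon C6, held on the face away from palladium, can reach the unsubstituted terminus C11 and close ring B as a cyclohexene in a 6-endo sense with C9=C10 inside the ring; attack at C9 would need a four-membered ring. The closest known reaction type is the palladium-catalysed intramolecular ipso-Friedel–Crafts allylic alkylation of para-tethered phenols (Tsuji–Trost dearomatization). No stereocentre is formed, because the trienone has a mirror plane through C3, C6 and ring B, so C6 is not yet stereogenic. The step needs C- over O-alkylation and para over ortho attack; the tether secures this, since only the para carbon can close a six-membered ring, while O-allylation is intermolecular, suppressed by dilution and reversible under the catalyst. Loss of a β-hydrogen from the π-allyl complex to a diene is the competing path and should be disfavoured by the base-free conditions at room temperature.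

Step 8
Reactants: 12 1,5,9-trimethylspiro[5.5]undeca-1,4,9-trien-3-one
Product: 14 (±)-1,5,5,9-tetramethylspiro[5.5]undeca-1,9-dien-3-one, via trimethylsilyl dienol ether 13 (not isolated)
Conditions: Me2CuLi (from MeLi, CuI), TMSCl, THF, −78 to −20 °C; then 1 M HCl, THF, 0 °C
Reagents that add atoms: lithium dimethylcuprate, [Li+].C[Cu-]C
Why: Chlorotrimethylsilane-accelerated Gilman conjugate addition to one of the two equivalent β-methyl enones builds the C5 gem-dimethyl group beside quaternary C6 and stops after one addition because the silyl dienol ether is no longer an acceptor; C6 becomes a stereocentre here, but an achiral reagent cannot tell the enantiotopic enones apart, so 14 is racemic by design and is resolved in step 9.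

Step 9
Reactants: 14 (±)-1,5,5,9-tetramethylspiro[5.5]undeca-1,9-dien-3-one
Product: 15 (6R,9S,10R)-9,10-epoxy-1,5,5,9-tetramethylspiro[5.5]undec-1-en-3-one
Conditions: Shi ketone (1,2:4,5-di-O-isopropylidene-D-erythro-2,3-hexodiulo-2,6-pyranose, 30 mol%), KHSO5 (Oxone), K2CO3, Bu4NHSO4, MeCN/CH2(OMe)2/aq. buffer pH 10.5, 0 °C; chromatographic separation of the two diastereomers
Reagents that add atoms: potassium peroxymonosulfate, [K+].[O-]S(=O)(=O)OO
Why: Shi asymmetric epoxidation attacks only the electron-rich C9=C10 alkene and, under catalyst control (spiro transition state), the same absolute face in both enantiomers of 14, so the racemate should become two separable diastereomers; the one with the oxirane oxygen anti to C5 across ring B is kept, which fixes C6, C9 and C10 in absolute terms at the price that at most half of the material follows this path.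

Step 10
Reactants: 15 (6R,9S,10R)-9,10-epoxy-1,5,5,9-tetramethylspiro[5.5]undec-1-en-3-one
Product: 17 (4RS,6S,9S,10R)-4-bromo-9,10-epoxy-1,5,5,9-tetramethylspiro[5.5]undec-1-en-3-one, via silyl dienol ether 16 (not isolated)
Conditions: LDA, TMSCl (in situ quench), THF, −78 °C; then NBS, THF, −78 °C
Reagents that add atoms: N-bromosuccinimide, O=C1CCC(=O)N1Br
Why: Kinetic deprotonation of the enone at its only α′-methylene (C4) with in situ silylation gives the 2-silyloxy diene, which N-bromosuccinimide brominates at C4 far faster than it touches the oxirane (enol ether bromination); the configuration at C4 is left open here because an α-bromo ketone epimerizes readily, and it is settled in step 13.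

Step 11
Reactants: 17 (4RS,6S,9S,10R)-4-bromo-9,10-epoxy-1,5,5,9-tetramethylspiro[5.5]undec-1-en-3-one
Product: 18 (4RS,6S,9S,10S)-4,10-dibromo-9-hydroxy-1,5,5,9-tetramethylspiro[5.5]undec-1-en-3-one
Conditions: Li2NiBr4 (from LiBr, NiBr2), THF, 0 °C to rt
Reagents that add atoms: dilithium tetrabromonickelate, [Li+].[Li+].Br[Ni-2](Br)(Br)Br
Why: Dilithium tetrabromonickelate is a soft, non-acidic bromide source that opens trisubstituted oxiranes by SN2 attack at the less substituted carbon, so bromide should enter C10 with inversion (ending syn to C5) while the tertiary carbinol C9 keeps its configuration; with ring A still an enone neither chair of ring B is favoured, so the reagent's own regiochemistry should decide.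

Step 12
Reactants: 18 (4RS,6S,9S,10S)-4,10-dibromo-9-hydroxy-1,5,5,9-tetramethylspiro[5.5]undec-1-en-3-one
Product: 19 (4RS,6S,9S,10S)-4,10-dibromo-9-chloro-1,5,5,9-tetramethylspiro[5.5]undec-1-en-3-one
Conditions: SOCl2, CH2Cl2, 0 °C to rt
Reagents that add atoms: thionyl chloride, O=S(Cl)Cl
Why: In this deoxychlorination the ionization of the tertiary chlorosulfite is assisted by the anti bromine on C10, and chloride opens the resulting bromonium ion at the more substituted carbon C9 from the face opposite bromine, so C9 is chlorinated with net retention and the trans bromochloride of the target results.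

Step 13
Reactants: 19 (4RS,6S,9S,10S)-4,10-dibromo-9-chloro-1,5,5,9-tetramethylspiro[5.5]undec-1-en-3-one
Product: 20 (3R,4S,6S,9S,10S)-4,10-dibromo-9-chloro-1,5,5,9-tetramethylspiro[5.5]undec-1-en-3-ol
Conditions: NaBH4, CeCl3·7H2O, MeOH, −78 °C; chromatographic separation of the two cis-bromohydrins
Reagents that add atoms: none
Why: Luche 1,2-reduction delivers hydride to the ketone anti to the pseudoaxial C4–Br bond, so each C4 epimer of 19 should give its own cis-bromohydrin; the two diastereomers are separated and the (3R,4S) isomer, with hydroxyl and bromine on the ring A face that carries C11, is taken on, while the other can be recycled by oxidation and epimerization.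

Step 14
Reactants: 20 (3R,4S,6S,9S,10S)-4,10-dibromo-9-chloro-1,5,5,9-tetramethylspiro[5.5]undec-1-en-3-ol
Product: 23 (1S,4R,6S,9S,10S)-4,10-dibromo-9-chloro-1,5,5,9-tetramethylspiro[5.5]undec-2-ene, via N-allyl sulfonylhydrazide 21 (not isolated), via allylic diazene 22 (not isolated)
Conditions: 2-nitrobenzenesulfonylhydrazide, PPh3, DEAD, THF, −30 °C to rt; crude product used directly
Reagents that add atoms: none
Why: In this Myers reductive 1,3-transposition, Mitsunobu displacement by the sulfonylhydrazide inverts C3, loss of sulfinic acid gives the monoalkyl diazene, and its retro-ene loss of N2 hands hydrogen to C1 on the face the nitrogen occupied, which removes the C3 oxygen, moves the alkene to C2=C3 and sets C1 with its methyl cis to the C4 bromine.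

Step 15
Reactants: 23 (1S,4R,6S,9S,10S)-4,10-dibromo-9-chloro-1,5,5,9-tetramethylspiro[5.5]undec-2-ene
Product: 24 (1S,4R,6S,9S,10S)-4,10-dibromo-9-chloro-1,5,5,9-tetramethylspiro[5.5]undecane
Conditions: KO2CN=NCO2K, AcOH, MeOH/CH2Cl2, 0 °C to rt
Reagents that add atoms: none
Why: Diimide reduction transfers hydrogen concertedly to the cis-disubstituted C2=C3 alkene and, unlike catalytic hydrogenation or hydride reagents, should leave the three carbon–halogen bonds untouched; no stereocentre changes.

Compound list
1 | 4-bromo-3,5-dimethylphenol | Cc1cc(O)cc(C)c1Br | starting material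
2 | (4-bromo-3,5-dimethylphenoxy)triisopropylsilane | Cc1cc(O[Si](C(C)C)(C(C)C)C(C)C)cc(C)c1Br | intermediate
3 | 4,4,5,5-tetramethyl-2-vinyl-1,3,2-dioxaborolane | C=CB1OC(C)(C)C(C)(C)O1 | starting material
4 | (4-ethenyl-3,5-dimethylphenoxy)triisopropylsilane | C=Cc1c(C)cc(O[Si](C(C)C)(C(C)C)C(C)C)cc1C | intermediate
5 | but-2-yn-1-ol | CC#CCO | starting material
6 | sodium 2,2-bis(2-methoxyethoxy)-3-methyl-2,5-dihydro-1,2-oxaaluminol-2-uide (cyclic vinylalanate) | CC1=CCO[Al-]1(OCCOC)OCCOC.[Na+] | intermediate (not isolated)
7 | (Z)-3-iodobut-2-en-1-ol | C/C(I)=C/CO | intermediate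
8 | 9-{2-[2,6-dimethyl-4-(triisopropylsilyloxy)phenyl]ethyl}-9-borabicyclo[3.3.1]nonane | Cc1cc(O[Si](C(C)C)(C(C)C)C(C)C)cc(C)c1CCB1C2CCCC1CCC2 | intermediate (not isolated)
9 | (Z)-5-[2,6-dimethyl-4-(triisopropylsilyloxy)phenyl]-3-methylpent-2-en-1-ol | OC/C=C(/C)CCc1c(C)cc(O[Si](C(C)C)(C(C)C)C(C)C)cc1C | intermediate
10 | (Z)-5-[2,6-dimethyl-4-(triisopropylsilyloxy)phenyl]-3-methylpent-2-en-1-yl methyl carbonate | COC(=O)OC/C=C(/C)CCc1c(C)cc(O[Si](C(C)C)(C(C)C)C(C)C)cc1C | intermediate
11 | (Z)-5-(4-hydroxy-2,6-dimethylphenyl)-3-methylpent-2-en-1-yl methyl carbonate | COC(=O)OC/C=C(/C)CCc1c(C)cc(O)cc1C | intermediate (key-step precursor)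
12 | 1,5,9-trimethylspiro[5.5]undeca-1,4,9-trien-3-one (achiral) | CC1=CC(=O)C=C(C)C12CCC(C)=CC2 | intermediate (key-step product)
13 | (±)-trimethyl[(1,5,5,9-tetramethylspiro[5.5]undeca-1,3,9-trien-3-yl)oxy]silane | CC1=CC(O[Si](C)(C)C)=CC(C)(C)C12CCC(C)=CC2 | intermediate (not isolated)
14 | (±)-1,5,5,9-tetramethylspiro[5.5]undeca-1,9-dien-3-one | CC1=CC(=O)CC(C)(C)C12CCC(C)=CC2 | intermediate
15 | (6R,9S,10R)-9,10-epoxy-1,5,5,9-tetramethylspiro[5.5]undec-1-en-3-one (oxirane oxygen anti to C5) | CC1=CC(=O)CC(C)(C)[C@]12CC[C@]3(C)O[C@@H]3C2 | intermediate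
16 | (6S,9S,10R)-9,10-epoxy-1,5,5,9-tetramethyl-3-(trimethylsilyloxy)spiro[5.5]undeca-1,3-diene | CC1=CC(O[Si](C)(C)C)=CC(C)(C)[C@]12CC[C@]3(C)O[C@@H]3C2 | intermediate (not isolated)
17 | (4RS,6S,9S,10R)-4-bromo-9,10-epoxy-1,5,5,9-tetramethylspiro[5.5]undec-1-en-3-one (both C4 epimers) | CC1=CC(=O)C(Br)C(C)(C)[C@]12CC[C@]3(C)O[C@@H]3C2 | intermediate
18 | (4RS,6S,9S,10S)-4,10-dibromo-9-hydroxy-1,5,5,9-tetramethylspiro[5.5]undec-1-en-3-one | CC1=CC(=O)C(Br)C(C)(C)[C@]12CC[C@](C)(O)[C@@H](Br)C2 | intermediate
19 | (4RS,6S,9S,10S)-4,10-dibromo-9-chloro-1,5,5,9-tetramethylspiro[5.5]undec-1-en-3-one | CC1=CC(=O)C(Br)C(C)(C)[C@]12CC[C@](C)(Cl)[C@@H](Br)C2 | intermediate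
20 | (3R,4S,6S,9S,10S)-4,10-dibromo-9-chloro-1,5,5,9-tetramethylspiro[5.5]undec-1-en-3-ol | CC1=C[C@@H](O)[C@@H](Br)C(C)(C)[C@]12CC[C@](C)(Cl)[C@@H](Br)C2 | intermediate
21 | N-[(3S,4S,6S,9S,10S)-4,10-dibromo-9-chloro-1,5,5,9-tetramethylspiro[5.5]undec-1-en-3-yl]-2-nitrobenzenesulfonohydrazide | CC1=C[C@H](N(N)S(=O)(=O)c3ccccc3[N+](=O)[O-])[C@@H](Br)C(C)(C)[C@]12CC[C@](C)(Cl)[C@@H](Br)C2 | intermediate (not isolated)
22 | [(3S,4S,6S,9S,10S)-4,10-dibromo-9-chloro-1,5,5,9-tetramethylspiro[5.5]undec-1-en-3-yl]diazene | CC1=C[C@H](N=N)[C@@H](Br)C(C)(C)[C@]12CC[C@](C)(Cl)[C@@H](Br)C2 | intermediate (not isolated)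
23 | (1S,4R,6S,9S,10S)-4,10-dibromo-9-chloro-1,5,5,9-tetramethylspiro[5.5]undec-2-ene | C[C@H]1C=C[C@@H](Br)C(C)(C)[C@]12CC[C@](C)(Cl)[C@@H](Br)C2 | intermediate
24 | (1S,4R,6S,9S,10S)-4,10-dibromo-9-chloro-1,5,5,9-tetramethylspiro[5.5]undecane | C[C@H]1CC[C@@H](Br)C(C)(C)[C@]12CC[C@](C)(Cl)[C@@H](Br)C2 | target

Total step count: 15. Longest linear sequence: 14 steps (steps 1, 2 and 4–15 from 4-bromo-3,5-dimethylphenol; step 3 is a one-step branch).

The three steps most likely to fail

Step 7: the π-allyl palladium intermediate may lose a β-hydrogen to a diene, or alkylate a second phenol on oxygen, faster than it closes the ring through its distal terminus. The fallback forms the same C6–C11 bond by anionic ipso alkylation of the phenoxide instead of π-allyl chemistry. It sets out from 9: PPh3/CCl4 converts the allylic alcohol without allylic shift into (Z)-{4-(5-chloro-3-methylpent-3-en-1-yl)-3,5-dimethylphenoxy}triisopropylsilane F1; buffered Bu4NF frees 4-[(Z)-5-chloro-3-methylpent-3-en-1-yl]-3,5-dimethylphenol F2; KOtBu in t-BuOH/THF at high dilution should close ring B by SN2 attack of the phenoxide para carbon on the primary allylic chloride. The route is rejoined at 12.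

Step 8: steric shielding of the β-carbon C5 by the neighbouring quaternary C6 may slow conjugate addition until 1,2-addition or enolization takes over. The fallback replaces the stoichiometric cuprate by nickel-catalysed methylalumination (AlMe3, Ni(acac)2 5 mol%, THF/Et2O, 0 °C), a method known to deliver methyl to hindered β,β-disubstituted enones. It sets out from 12, passes through the dimethylaluminium dienolate F3, and after aqueous acid work-up comes back at 14.

Step 11: regiocontrol in the oxirane opening may be lost (bromide attack at the tertiary carbon under lithium assistance), or bromine may migrate or eliminate from the bromonium ion in step 12. The fallback gives up the stepwise oxirane route for direct alkene bromochlorination with separation of the facial isomers. It sets out from 15: deoxygenation (MeReO3 cat., PPh3, benzene, 80 °C) returns the alkene as single-enantiomer (6R)-1,5,5,9-tetramethylspiro[5.5]undeca-1,9-dien-3-one F4; LDA/TMSCl gives the silyl dienol ether F5 and NBS the bromo enone (4RS,6S)-4-bromo-1,5,5,9-tetramethylspiro[5.5]undeca-1,9-dien-3-one F6; Bu4N·BrCl2 in CH2Cl2 at −78 °C should add bromine and chlorine anti and Markovnikov to C9=C10 on both faces; the adduct with bromine on C10 syn to C5 is separated by chromatography. This adduct is 19, where the route is rejoined.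

Further compounds
F1 | step 7 | (Z)-{4-(5-chloro-3-methylpent-3-en-1-yl)-3,5-dimethylphenoxy}triisopropylsilane | ClC/C=C(/C)CCc1c(C)cc(O[Si](C(C)C)(C(C)C)C(C)C)cc1C
F2 | step 7 | 4-[(Z)-5-chloro-3-methylpent-3-en-1-yl]-3,5-dimethylphenol | ClC/C=C(/C)CCc1c(C)cc(O)cc1C
F3 | step 8 | (±)-dimethyl[(1,5,5,9-tetramethylspiro[5.5]undeca-1,3,9-trien-3-yl)oxy]alumane | CC1=CC(O[Al](C)C)=CC(C)(C)C12CCC(C)=CC2
F4 | step 11 | (6R)-1,5,5,9-tetramethylspiro[5.5]undeca-1,9-dien-3-one | CC1=CC(=O)CC(C)(C)[C@]12CCC(C)=CC2
F5 | step 11 | (6S)-trimethyl[(1,5,5,9-tetramethylspiro[5.5]undeca-1,3,9-trien-3-yl)oxy]silane | CC1=CC(O[Si](C)(C)C)=CC(C)(C)[C@]12CCC(C)=CC2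
F6 | step 11 | (4RS,6S)-4-bromo-1,5,5,9-tetramethylspiro[5.5]undeca-1,9-dien-3-one | CC1=CC(=O)C(Br)C(C)(C)[C@]12CCC(C)=CC2
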